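The target is what I count, and in the earlier runs it levels off below the starting material charged, at a height that goes with the partner.

| flask | starting material | second substrate | partner | free catalyst | temperature | remark | time |
|---|---|---|---|---|---|---|---|
| beta | 0.31 M | 1 equiv | 1.5 equiv | 0.5 mol% | 80 °C | run made earlier |  |
| gamma | 0.75 M | 1 equiv | 1.5 equiv | 0.5 mol% | 102 °C | run made earlier |  |
| eta | 0.24 M | 1 equiv | 1.3 equiv | 0.5 mol% | 80 °C | run made earlier |  |
| midnight | 0.24 M | 1.50 equiv | 1.50 equiv | 0.12 mol% | 70 °C |  | 4.0 min |
| summer | 0.40 M | 1.00 equiv | 2.20 equiv | 0.5 mol% | 110 °C |  | 4.0 min |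
| noon | 0.24 M | 1.00 equiv | 1.50 equiv | 0.5 mol% | 70 °C |  | 4.0 min |
| autumn | 0.50 M | 1.00 equiv | 1.50 equiv | 0.3 mol% | 70 °C |  | 4.0 min |

| beta: time / s | beta: target / % | gamma: time / s | gamma: target / % | eta: time / s | eta: target / % |
|---|---|---|---|---|---|
| 25.0 | 64.2 | 10.0 | 77.2 | 10.0 | 28.2 |
| 50.0 | 76.6 | 15.0 | 79.4 | 20.0 | 42.3 |
| 80.0 | 82.0 | 25.0 | 79.6 | 50.0 | 61.3 |
| 120 | 83.6 | 40.0 | 80.4 | 120 | 71.7 |

(readings scatter by 1 percentage point)

1. ranking by amount of target, in percent of the starting material charged, from high to low, at 4.0 min (midnight / summer / noon / autumn)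
2. the amount of target, in percent of the starting material charged of the flask you put first, at 4.0 min
3. the amount of target, in percent of the starting material charged of the flask you put last, at 4.0 min

The beta run, nearly level at 83.6% on 1.5 equiv of partner, gives 0.557 of target per partner. I call this ratio of final target to partner charged, both counted on the starting material, the partner yield, and I treat the partner as the limiting reagent. The gamma run, hotter at 102 °C, reads 0.536.

Now I turn the question round. Summer carries more partner than noon, so what would have to be true for summer to finish below noon? If noon reaches 83.6% at the beta yield, summer must fall to a partner yield of 0.380. That lies 0.156 below the gamma reading. The margin is less safe than it looks, though. Summer is hotter still, at 110 °C, and its catalyst per litre is about half of gamma's, with [starting material] at 0.40 M against 0.75 M. I expect both to favour any waste of partner. I still commit to summer first, with autumn and noon close together and midnight last, since midnight has a quarter of noon's loading.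

The forecast gives summer > autumn > noon > midnight, with 93% (range 85% to 99%) for the first flask and 70% (range 52% to 82%) for the last, holding for summer that “partner is no longer limiting”.

The flasks give autumn > noon > summer > midnight, with 88.3%, 85.8%, 74.7% and 52.0%.

    starting material + free catalyst ⇌ catalyst intermediate A (K = 12.2 M⁻¹, k = 288 M⁻¹ s⁻¹, Ea = 35.0 kJ mol⁻¹, ΔH = −55.0 kJ mol⁻¹)
    second substrate + free catalyst ⇌ catalyst intermediate B (K = 3.53 M⁻¹, k = 22.5 M⁻¹ s⁻¹, Ea = 44.0 kJ mol⁻¹, ΔH = −44.0 kJ mol⁻¹)
    partner → decomposed reagent (k = 0.00204 s⁻¹, Ea = 95.0 kJ mol⁻¹)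
    starting material + partner → uncatalysed product (k = 0.00552 M⁻¹ s⁻¹, Ea = 83.0 kJ mol⁻¹)
    partner + catalyst intermediate B → free catalyst + second product (k = 25.6 M⁻¹ s⁻¹, Ea = 59.0 kJ mol⁻¹)
    partner + catalyst intermediate A → free catalyst + target (k = 23.3 M⁻¹ s⁻¹, Ea = 63.0 kJ mol⁻¹)
    (constants at 70 °C)

Summer's partner yield comes out at 0.340, below the line of 0.380, with partner down to 0% at 4.0 min, so my first place was wrong. Autumn's yield is 0.589. A neighbour of autumn charged with 0.900 equiv of partner makes 59.9% of target, a yield of 0.666, which is higher than autumn's. Midnight stands last mainly because of the reverse step, catalyst intermediate A to starting material + free catalyst: with that step taken away, midnight gives 81.2% of target instead of 52.0%.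

The readings were computed for an exercise.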